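**Assumption:** the target is drawn as the free aryl hydrogen sulfate, so the last step ends with a cold acidification that should deliver this acid form; the sodium salt formed just before it is the form suited to storage.

## Structural features

The target is a flavone: a benzo-fused 4-pyranone (ring A fused to ring C across C4a–C8a) that carries ring B on C2 through the single bond C2–C1'. It has no stereocenter. Ring A has the phloroglucinol pattern, with O1 on C8a, a free hydroxyl on C5 and the hydrogen sulfate on O7; ring B has the isovanillin pattern (3'-OH, 4'-OMe). Three phenolic oxygens must be told apart: O5 is peri to the C4 carbonyl and chelated, O7 is the most acidic hydroxyl (a vinylogous acid through ring C), and O3' is an ordinary guaiacol-type phenol that would compete with O7 for a sulfating agent. The aryl hydrogen sulfate is the fragile group: acid hydrolyses it, it makes its carrier very polar, and it does not survive organometallic reagents, so it must come last and be followed only by neutral or basic operations. The real difficulty is regiochemical: C4a is a fully substituted carbon between C5–O and C8a–O1 that must receive the carbonyl carbon C4, and the ring oxygens must end in three different states. The key step exploits the adjacent pair C8a/C4a of ring A together with the oxygen on C5. An oxygen nucleophile on C8a and an acyl carbon on C4a, beside an alkoxy group, is the polarity that a 3-alkoxy-aryne imposes on a carboxylic acid. The atoms O1, C2, C3 and C4 of ring C map onto the carboxyl oxygen, the two alkyne carbons and the carboxyl carbon of an arylpropiolic acid.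

## Logic of the disconnections

**15 to 13 (through 14).** The O7–S bond and the acyl C–O bond on O3' are cut. The sulfate is removed first in the retrosynthetic sense because nothing acidic or organometallic may follow it. The gain is a neutral, chromatographable precursor. The forward step must sulfate O7 and not O5, which the chelation of the 5-OH to the C4 carbonyl should secure. The group on O3' must fall to hydroxide, which an aryl sulfate monoester tolerates.

**13 to 12.** The two benzylic O–C bonds on O5 and O7 are cut. Both ring-A oxygens can carry the same group, since chelation tells them apart later. The group must differ from the ester on O3' and must come off without touching that ester or the C2=C3 bond, which points to hydrogenolysis.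

**12 to 5 and 9 (key).** The bonds C8a–O1, C4a–C4 and O1–C2 are cut, which opens ring C and separates ring A from the rest. In one sentence: 10, set free from 5, inserts into the carboxyl C–O bond of 9, and the phenoxide so formed (11) closes ring C onto the alkyne. The cut is made here because the two carbons of the aryne become C8a and C4a, and the alkoxy group beside the triple bond decides which of them takes the oxygen. The gain is the whole C15 skeleton at the final oxidation level from two benzene derivatives, with the three oxygens already in two orthogonal protection classes. The forward step must add oxygen at the aryne carbon remote from the neighbouring alkoxy group, transfer the acyl group faster than the aryl anion is protonated, and close 6-endo.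

**5 to 2 to 1 (through 3 and 4).** The C–Si bond and the O–S bond of the triflate are cut, then the C–Br bond. The silyl group is brought from oxygen to carbon by an anionic 1,3-shift, so the bromine only marks the position. The two positions ortho to the hydroxyl of 1 are equivalent by symmetry, so only ortho versus para selectivity is asked of the bromination. 1 is a catalogue compound.

**9 to 7 and 8, then 7 to 6.** The C(sp2)–C(sp) bond between ring B and the alkyne is cut, then the acyl C–O bond on O3'. This leaves a commercial iodophenol and propiolic acid. The coupling must keep the carboxyl group, which calls for a copper-free protocol near room temperature.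

## Other disconnections considered

**Alternative 1:** the first route that comes to mind cuts C2–O1 and the C2–C3 bond. A Claisen–Schmidt condensation of 1-[2,4-bis(benzyloxy)-6-hydroxyphenyl]ethanone A1 with 4-methoxy-3-(methoxymethoxy)benzaldehyde A2 would give chalcone A3. Iodine in hot DMSO would then close and dehydrogenate ring C. This is the default plan and fails the first test. On chemical grounds it builds ring C in two operations and reaches the flavone oxidation level only through an extra oxidation. The hot hydroxide of the aldol step excludes a base-labile group on O3', so an acid-labile group would be needed there, and its removal would clash with the acid-sensitive sulfate at the end. The hydrogen iodide formed in the oxidative closure also threatens the chelated 5-O-benzyl ether.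

**Alternative 2:** a three-component cut of C4a–C4, C4–C3 and O1–C2. Palladium-catalysed carbonylative coupling of 3,5-bis(benzyloxy)-2-iodophenol A4 with carbon monoxide and 5-ethynyl-2-methoxyphenyl pivalate A5, followed by closure in the same flask, would give 12. This is a serious plan of equal length. However, oxidative addition must occur at an electron-rich iodide flanked by two ortho oxygen substituents, where direct alkyne coupling without carbon monoxide uptake (leading to a benzofuran) competes. The acyl–palladium route also often gives 5-exo closure. In the chosen plan the crowded C4a–C4 bond is made intramolecularly by an aryl anion, and no gas or transition metal is needed in the key step.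

**Alternative 3:** a biomimetic cut through ring A (C4a–C8a side, bond C4a–C5 or C8–C8a formed by Claisen condensation). Methyl 9-[3-(benzyloxy)-4-methoxyphenyl]-3,5,7-trioxonon-8-ynoate A6 would be folded by intramolecular Claisen condensation to the trihydroxyphenyl ynone A7, which would close to the flavone A8. The chain has several competing folding modes: aldol closure to a resorcylate, lactonisation to a 4-hydroxy-2-pyranone, and addition of an enol oxygen of the chain to the ynone to give a monocyclic 4-pyranone. Nothing in A6 favours the Claisen mode. The chain also takes more steps to assemble than ring A is worth, since the phloroglucinol ring can be bought, and A8 arrives with O5 and O7 both free and no handle beyond chelation.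

Key step: step 5

## Route

Step 1
Reactants: 1 3,5-bis(benzyloxy)phenol
Product: 2 3,5-bis(benzyloxy)-2-bromophenol
Conditions: NBS (1.0 equiv), i-Pr2NH (0.1 equiv), CH2Cl2, −78 °C to 0 °C
Reagents that add atoms: N-bromosuccinimide, O=C1CCC(=O)N1Br
Why: Amine-mediated ortho-selective electrophilic bromination of a phenol; the two ortho positions are equivalent by symmetry, the para position lies between two benzyloxy groups and is more hindered, and one equivalent at low temperature should limit dibromination.

Step 2
Reactants: 2 3,5-bis(benzyloxy)-2-bromophenol
Product: 5 3,5-bis(benzyloxy)-2-(trimethylsilyl)phenyl trifluoromethanesulfonate, via aryl silyl ether 3 (not isolated), via lithium silylphenoxide 4 (not isolated)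
Conditions: (Me3Si)2NH, THF, 70 °C, then evaporation; n-BuLi, THF, −100 °C; then Tf2O, −100 °C to −78 °C
Reagents that add atoms: hexamethyldisilazane, C[Si](C)(C)N[Si](C)(C)C; trifluoromethanesulfonic anhydride, O=S(=O)(OS(=O)(=O)C(F)(F)F)C(F)(F)F
Why: O-Silylation, bromine–lithium exchange, anionic 1,3-retro-Brook shift of silicon from oxygen to the lithiated carbon, and triflation of the resulting phenoxide, the standard one-flask route to ortho-silylaryl triflates; exchange at −100 °C should outrun deprotonation of the benzyl ethers.

Step 3
Reactants: 6 5-iodo-2-methoxyphenol
Product: 7 5-iodo-2-methoxyphenyl pivalate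
Conditions: t-BuCOCl, Et3N, DMAP (cat.), CH2Cl2, 0 °C to rt
Reagents that add atoms: pivaloyl chloride, CC(C)(C)C(=O)Cl
Why: Acylation of a phenol; the pivalate is chosen because it should resist fluoride and amidine base in the next two steps, survive hydrogenolysis, and fall to hydroxide at the end.

Step 4
Reactants: 7 5-iodo-2-methoxyphenyl pivalate; 8 propiolic acid
Product: 9 3-[4-methoxy-3-(pivaloyloxy)phenyl]prop-2-ynoic acid
Conditions: Pd(PPh3)4 (5 mol%), DBU (2.2 equiv), DMSO, 30 °C; aq. HCl work-up
Reagents that add atoms: none
Why: Copper-free Sonogashira-type coupling of an aryl iodide with propiolic acid (oxidative addition to zerovalent palladium, carbopalladation-free alkynyl transfer from the amidinium propiolate); without copper and near room temperature the carboxyl group should be kept.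

Step 5
Reactants: 5 3,5-bis(benzyloxy)-2-(trimethylsilyl)phenyl trifluoromethanesulfonate; 9 3-[4-methoxy-3-(pivaloyloxy)phenyl]prop-2-ynoic acid
Product: 12 5,7-bis(benzyloxy)-2-[4-methoxy-3-(pivaloyloxy)phenyl]-4H-chromen-4-one, via aryne 10 (not isolated), via hydroxyaryl ynone 11 (not isolated)
Conditions: CsF (4 equiv), THF, 125 °C, sealed tube; 5 in excess (1.5 equiv)
Reagents that add atoms: none
Why: Fluoride attacks silicon of 5 and expels triflate to give aryne 10. The carboxylate of 9 adds through oxygen to the aryne carbon remote from the neighbouring benzyloxy group (the former C–OTf carbon), because this terminus is the more distorted and electrophilic one and the aryl anion that develops on the other carbon sits beside the inductively withdrawing C5–O bond; the second benzyloxy group, meta and para to the two aryne carbons, has only a weak say. The aryl anion then attacks the ester carbonyl beside it (anionic ortho-Fries-type 1,3-acyl shift through a four-membered alkoxide), which gives the phenoxide of 11 with O1 on C8a and C4 on C4a. This phenoxide closes ring C by 6-endo-dig conjugate addition to the alkyne carbon that bears ring B, and protonation at C3 gives 12. The closest known reaction type is the formal insertion of arynes into the C–O bond of carboxylic acids to give ortho-hydroxyaryl ketones, which with unsaturated acids runs on to the cyclised chromanone or chromone. Acyl transfer must beat protonation of the aryl anion, which the aprotic medium and the intramolecular nature of the shift should secure, and it must beat carbanion addition to the alkyne, which the preferred Z conformation of the aryl ester prevents by holding the alkyne away from the anion. The 6-endo mode is preferred over 5-exo closure to the aurone because the ynone is polarised towards its beta carbon and neither an alkynophilic metal nor a protic solvent is present. No stereocenter is formed.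

Step 6
Reactants: 12 5,7-bis(benzyloxy)-2-[4-methoxy-3-(pivaloyloxy)phenyl]-4H-chromen-4-one
Product: 13 5,7-dihydroxy-2-[4-methoxy-3-(pivaloyloxy)phenyl]-4H-chromen-4-one
Conditions: H2 (1 atm), 10% Pd/C (palladium on carbon), EtOAc/THF, rt
Reagents that add atoms: none
Why: Hydrogenolysis of aryl benzyl ethers; the pivalate and the methyl ether are inert, and the C2=C3 bond of a flavone, part of a cross-conjugated vinylogous ester, should not be reduced at one atmosphere and room temperature if the reaction is stopped after uptake of two equivalents.

Step 7
Reactants: 13 5,7-dihydroxy-2-[4-methoxy-3-(pivaloyloxy)phenyl]-4H-chromen-4-one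
Product: 15 luteolin 4'-methyl ether 7-sulfate [5-hydroxy-2-(3-hydroxy-4-methoxyphenyl)-4-oxo-4H-chromen-7-yl hydrogen sulfate], via pyridinium sulfate 14 (not isolated)
Conditions: SO3·pyridine (3 equiv), pyridine, 0 °C to rt; then H2O, NaOH (0.5 M), 0 °C to rt; then 1 M HCl to pH 2, 0 °C, C18 desalting, lyophilisation
Reagents that add atoms: sulfur trioxide–pyridine complex, O=S(=O)([O-])[n+]1ccccc1
Why: O-Sulfation of a phenol with a sulfur trioxide–amine complex, then saponification of an activated aryl ester in the same flask; the 7-OH is the only free hydroxyl that is not chelated (the 5-OH is held by the hydrogen bond to the C4 carbonyl and O3' is acylated), and an aryl sulfate monoester anion should resist hydroxide at room temperature and brief cold dilute acid.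

## Compound list

1 | 3,5-bis(benzyloxy)phenol | Oc1cc(OCc2ccccc2)cc(OCc2ccccc2)c1 | starting material
2 | 3,5-bis(benzyloxy)-2-bromophenol | Oc1cc(OCc2ccccc2)cc(OCc2ccccc2)c1Br | intermediate
3 | [3,5-bis(benzyloxy)-2-bromophenoxy]trimethylsilane | C[Si](C)(C)Oc1cc(OCc2ccccc2)cc(OCc2ccccc2)c1Br | intermediate
4 | lithium 3,5-bis(benzyloxy)-2-(trimethylsilyl)phenoxide | [Li+].[O-]c1cc(OCc2ccccc2)cc(OCc2ccccc2)c1[Si](C)(C)C | intermediate
5 | 3,5-bis(benzyloxy)-2-(trimethylsilyl)phenyl trifluoromethanesulfonate | C[Si](C)(C)c1c(OCc2ccccc2)cc(OCc2ccccc2)cc1OS(=O)(=O)C(F)(F)F | intermediate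
6 | 5-iodo-2-methoxyphenol | COc1ccc(I)cc1O | starting material
7 | 5-iodo-2-methoxyphenyl pivalate | COc1ccc(I)cc1OC(=O)C(C)(C)C | intermediate
8 | propiolic acid | C#CC(=O)O | starting material
9 | 3-[4-methoxy-3-(pivaloyloxy)phenyl]prop-2-ynoic acid | COc1ccc(C#CC(=O)O)cc1OC(=O)C(C)(C)C | intermediate
10 | 3,5-bis(benzyloxy)benzyne | C1#CC(OCc2ccccc2)=CC(OCc2ccccc2)=C1 | intermediate
11 | 1-[2,4-bis(benzyloxy)-6-hydroxyphenyl]-3-[4-methoxy-3-(pivaloyloxy)phenyl]prop-2-yn-1-one (present in the flask as its cesium phenoxide) | COc1ccc(C#CC(=O)c2c(O)cc(OCc3ccccc3)cc2OCc2ccccc2)cc1OC(=O)C(C)(C)C | intermediate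
12 | 5,7-bis(benzyloxy)-2-[4-methoxy-3-(pivaloyloxy)phenyl]-4H-chromen-4-one | COc1ccc(-c2cc(=O)c3c(OCc4ccccc4)cc(OCc4ccccc4)cc3o2)cc1OC(=O)C(C)(C)C | intermediate
13 | 5,7-dihydroxy-2-[4-methoxy-3-(pivaloyloxy)phenyl]-4H-chromen-4-one | COc1ccc(-c2cc(=O)c3c(O)cc(O)cc3o2)cc1OC(=O)C(C)(C)C | intermediate
14 | pyridinium 5-hydroxy-2-[4-methoxy-3-(pivaloyloxy)phenyl]-4-oxo-4H-chromen-7-yl sulfate | COc1ccc(-c2cc(=O)c3c(O)cc(OS(=O)(=O)[O-])cc3o2)cc1OC(=O)C(C)(C)C.c1cc[nH+]cc1 | intermediate
15 | luteolin 4'-methyl ether 7-sulfate | COc1ccc(-c2cc(=O)c3c(O)cc(OS(=O)(=O)O)cc3o2)cc1O | target

## Step count and risk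

Total step count: 7. Longest linear sequence: 5 steps (steps 1, 2, 5, 6, 7; the branch through steps 3 and 4 is equally long).

**Step 5 (key step).** The aryl anion may be protonated before the acyl shift, which would stop at simple O-arylation of the acid. The propiolate may lose carbon dioxide at 125 °C, part of the material may close 5-exo, and fluoride may cleave the pivalate. Fallback, from 2 and 9, returning at 11 and then 12: esterification with DCC and DMAP should give 3,5-bis(benzyloxy)-2-bromophenyl 3-[4-methoxy-3-(pivaloyloxy)phenyl]prop-2-ynoate F1. Treatment with t-BuLi (2 equiv) in THF/Et2O at −100 °C should trigger bromine–lithium exchange and an anionic Fries shift, giving 11 after protonation. K2CO3 in acetone should then close 11 to 12. The acyl transfer then happens at low temperature, without an aryne and without fluoride.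

**Step 1.** Bromination may go para to the hydroxyl (between the two benzyloxy groups) or twice, since all three free ring positions are strongly activated. Fallback, from 1, returning at 5 and bypassing steps 1 and 2: isopropyl isocyanate with Et3N should give 3,5-bis(benzyloxy)phenyl N-isopropylcarbamate F2. N-Silylation in the flask (TBSOTf, TMEDA), carbamate-directed ortho-lithiation (n-BuLi, TMEDA, −78 °C) and quenching with Me3SiCl should give 3,5-bis(benzyloxy)-2-(trimethylsilyl)phenyl N-isopropylcarbamate F3. Cleavage with DBU and Et2NH in MeCN, followed by PhNTf2 in the same flask, should give 5. The site is then fixed by the directing group and not by electrophilic selectivity.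

**Step 4.** The product may decarboxylate under palladium and base, and the resulting alkyne may couple a second time to a diarylalkyne. Fallback, from 7, returning at 9: Sonogashira coupling with trimethylsilylacetylene (PdCl2(PPh3)2, CuI, Et3N) should give 2-methoxy-5-[(trimethylsilyl)ethynyl]phenyl pivalate F4. Fluoride-mediated carboxylation of the alkynylsilane (CsF, CO2 at 1 atm, DMSO, rt, then acid) should give 9, so the carboxyl group is introduced only after all palladium chemistry.

**Step 7.** Excess reagent may sulfate the chelated 5-OH as well, and the sulfate may be partly hydrolysed during the cold acidification. The product is too polar for easy separation from such by-products. Fallback, from 13, returning at 15: 2,2,2-trichloroethyl chlorosulfate with Et3N and DMAP in THF should give the neutral, silica-stable diester 5-hydroxy-2-[4-methoxy-3-(pivaloyloxy)phenyl]-4-oxo-4H-chromen-7-yl 2,2,2-trichloroethyl sulfate F5, on which regiochemistry and purity can be settled. Zn dust and HCO2NH4 in MeOH should unmask it to ammonium 5-hydroxy-2-[4-methoxy-3-(pivaloyloxy)phenyl]-4-oxo-4H-chromen-7-yl sulfate F6. LiOH in aqueous MeOH and the same cold acidification should then give 15.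

**Step 6.** The C2=C3 bond may be over-reduced to the flavanone, or hydrogenolysis may stall. Fallback, from 12, returning at 13: Lewis-acid debenzylation with BCl3 and pentamethylbenzene as cation scavenger in CH2Cl2 at −78 °C, which should leave the pivalate and the 4'-methyl ether alone. This fallback makes no new compound (F0).

## Further compounds

F1 | step 5 | 3,5-bis(benzyloxy)-2-bromophenyl 3-[4-methoxy-3-(pivaloyloxy)phenyl]prop-2-ynoate | COc1ccc(C#CC(=O)Oc2cc(OCc3ccccc3)cc(OCc3ccccc3)c2Br)cc1OC(=O)C(C)(C)C
F2 | step 1 | 3,5-bis(benzyloxy)phenyl N-isopropylcarbamate | CC(C)NC(=O)Oc1cc(OCc2ccccc2)cc(OCc2ccccc2)c1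
F3 | step 1 | 3,5-bis(benzyloxy)-2-(trimethylsilyl)phenyl N-isopropylcarbamate | CC(C)NC(=O)Oc1cc(OCc2ccccc2)cc(OCc2ccccc2)c1[Si](C)(C)C
F4 | step 4 | 2-methoxy-5-[(trimethylsilyl)ethynyl]phenyl pivalate | COc1ccc(C#C[Si](C)(C)C)cc1OC(=O)C(C)(C)C
F5 | step 7 | 5-hydroxy-2-[4-methoxy-3-(pivaloyloxy)phenyl]-4-oxo-4H-chromen-7-yl 2,2,2-trichloroethyl sulfate | COc1ccc(-c2cc(=O)c3c(O)cc(OS(=O)(=O)OCC(Cl)(Cl)Cl)cc3o2)cc1OC(=O)C(C)(C)C
F6 | step 7 | ammonium 5-hydroxy-2-[4-methoxy-3-(pivaloyloxy)phenyl]-4-oxo-4H-chromen-7-yl sulfate | COc1ccc(-c2cc(=O)c3c(O)cc(OS(=O)(=O)[O-])cc3o2)cc1OC(=O)C(C)(C)C.[NH4+]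
F0 | step 6 | none | none
A1 | alternative 1 | 1-[2,4-bis(benzyloxy)-6-hydroxyphenyl]ethanone | CC(=O)c1c(O)cc(OCc2ccccc2)cc1OCc1ccccc1
A2 | alternative 1 | 4-methoxy-3-(methoxymethoxy)benzaldehyde | COCOc1cc(C=O)ccc1OC
A3 | alternative 1 | (E)-1-[2,4-bis(benzyloxy)-6-hydroxyphenyl]-3-[4-methoxy-3-(methoxymethoxy)phenyl]prop-2-en-1-one | COCOc1cc(/C=C/C(=O)c2c(O)cc(OCc3ccccc3)cc2OCc2ccccc2)ccc1OC
A4 | alternative 2 | 3,5-bis(benzyloxy)-2-iodophenol | Oc1cc(OCc2ccccc2)cc(OCc2ccccc2)c1I
A5 | alternative 2 | 5-ethynyl-2-methoxyphenyl pivalate | COc1ccc(C#C)cc1OC(=O)C(C)(C)C
A6 | alternative 3 | methyl 9-[3-(benzyloxy)-4-methoxyphenyl]-3,5,7-trioxonon-8-ynoate | COC(=O)CC(=O)CC(=O)CC(=O)C#Cc1ccc(OC)c(OCc2ccccc2)c1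
A7 | alternative 3 | 3-[3-(benzyloxy)-4-methoxyphenyl]-1-(2,4,6-trihydroxyphenyl)prop-2-yn-1-one | O=C(C#Cc1ccc(OC)c(OCc2ccccc2)c1)c1c(O)cc(O)cc1O
A8 | alternative 3 | 2-[3-(benzyloxy)-4-methoxyphenyl]-5,7-dihydroxy-4H-chromen-4-one | COc1ccc(-c2cc(=O)c3c(O)cc(O)cc3o2)cc1OCc1ccccc1
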